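**Target:** (S)-14-methylhexadecyl 2,3-dihydroxybenzoate, C24H40O4. There is one stereocentre, C14. Its CIP order is long chain > ethyl > methyl, which gives S.

**Assumption:** the in-situ Grignard preparation is counted as its own step, and protecting or activating reagents are listed with SMILES but not numbered.

## Retrosynthetic overview
1. Disconnect the ester C–O bond to give (S)-14-methylhexadecan-1-ol (13) and 2,3-bis(benzyloxy)benzoic acid (16). The catechol is unmasked last by hydrogenolysis.
2. Disconnect C15–C16 (CH2OTs + Me2CuLi), then C12–C13 (Cu-catalysed coupling of a C12 Grignard with a C4 tosylate).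
3. The C4 unit comes from prochiral 2-methylpropane-1,3-diol. A lipase-catalysed desymmetrisation sets C14, and no bond to C14 is touched afterwards.
4. The acetylated arm becomes the long chain and the free-OH arm becomes the ethyl group. This converts the (S)-monoacetate into the (S)-target.
5. No ring is formed. The only ring, the arene, is bought as 2,3-dihydroxybenzoic acid.

## Route

**Step 1**
Reactants: 1, 2-methylpropane-1,3-diol (achiral, prochiral)
Product: 2, (S)-3-hydroxy-2-methylpropyl acetate
Conditions: lipase (Pseudomonas fluorescens lipase, Amano AK), vinyl acetate (3 equiv), CHCl3, 30 °C. Follow by chiral GC and stop at ≥98% ee (about 50–60% diacetate, about 40–45% of 2). Filter off the enzyme, concentrate below 30 °C and use at once. The diacetate can be methanolysed back to 1.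
Reagents that add atoms: vinyl acetate, CC(=O)OC=C
Why: In this lipase-catalysed enantioselective desymmetrisation (irreversible transesterification), the enzyme acylates the pro-S CH2OH faster, matching its known S-preference for 2-methylalkan-1-ols, and then preferentially over-acylates the minor R-monoacetate to the achiral diacetate, so the ee rises with conversion.

**Step 2**
Reactants: 2
Product: 3, (R)-3-[(tert-butyldiphenylsilyl)oxy]-2-methylpropyl acetate (same spatial arrangement; the descriptor changes only through CIP ranking)
Conditions: TBDPSCl (1.1 equiv), imidazole (2.2 equiv), CH2Cl2, 0 °C → rt. The diacetate carried over from Step 1 is removed by chromatography here.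
Reagents that add atoms: TBDPSCl, CC(C)(C)[Si](Cl)(c1ccccc1)c1ccccc1
Why: Prompt silylation of the primary alcohol under mild imidazole conditions blocks the degenerate 1,3-O→O acyl shift, which is the only pathway that could racemise 2.

**Step 3**
Reactants: 3
Product: 4, (R)-3-[(tert-butyldiphenylsilyl)oxy]-2-methylpropan-1-ol
Conditions: K2CO3 (0.5 equiv), MeOH, 0 °C → rt, 1–2 h. Check ee by chiral HPLC or Mosher ester.
Reagents that add atoms: none
Why: Zemplén-type methanolysis removes the acetate, while the bulky TBDPS ether is neither cleaved nor migrated under these conditions (4 is a configurationally stable, widely used building block).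

**Step 4**
Reactants: 4
Product: 5, (S)-3-[(tert-butyldiphenylsilyl)oxy]-2-methylpropyl 4-methylbenzenesulfonate
Conditions: TsCl (1.3 equiv), Et3N, DMAP (cat.), CH2Cl2, 0 °C → rt
Reagents that add atoms: TsCl, Cc1ccc(cc1)S(Cl)(=O)=O
Why: Sulfonylation occurs at oxygen only, so the adjacent stereocentre is untouched and the arm is activated for C–C coupling.

**Step 5**
Reactants: 6, 12-bromododecan-1-ol
Product: 7, benzyl 12-bromododecyl ether
Conditions: benzyl 2,2,2-trichloroacetimidate (1.3 equiv), TfOH (5 mol %), cyclohexane/CH2Cl2 2:1, 0 °C → rt
Reagents that add atoms: benzyl 2,2,2-trichloroacetimidate, N=C(OCc1ccccc1)C(Cl)(Cl)Cl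
Why: Acid-catalysed imidate benzylation avoids forming an alkoxide, so the primary bromide is not displaced, and benzyl introduces no new stereocentre.

**Step 6**
Reactants: 7
Product: 8, [12-(benzyloxy)dodecyl]magnesium bromide (about 0.5 M in THF, titrated, used directly)
Conditions: Mg turnings (activated with BrCH2CH2Br), THF, slow addition, 40–45 °C
Reagents that add atoms: magnesium, [Mg]
Why: Grignard formation from a primary bromide is standard, the benzyl ether is inert, and slow addition limits Wurtz dimerisation.

**Step 7**
Reactants: 5 and 8 (1.8 equiv)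
Product: 9, tert-butyl{[(2R)-15-(benzyloxy)-2-methylpentadecyl]oxy}diphenylsilane
Conditions: Li2CuCl4 (5 mol %), THF, −78 °C → rt, 12 h. The crude product may be carried forward, because non-polar by-products separate easily after Step 8.
Reagents that add atoms: none
Why: The Cu-catalysed Kochi/Schlosser–Fouquet sp3–sp3 coupling of a primary tosylate with a primary alkyl Grignard is well precedented for β-methyl tosylates, forms C12–C13 by substitution at CH2, and does not involve the stereocentre.

**Step 8**
Reactants: 9
Product: 10, (R)-15-(benzyloxy)-2-methylpentadecan-1-ol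
Conditions: TBAF (1.5 equiv), THF, rt. The Mosher ester confirms the ee.
Reagents that add atoms: none
Why: Fluoride-mediated desilylation is orthogonal to the benzyl ether.

**Step 9**
Reactants: 10
Product: 11, (R)-15-(benzyloxy)-2-methylpentadecyl 4-methylbenzenesulfonate
Conditions: TsCl (1.3 equiv), Et3N, DMAP (cat.), CH2Cl2, 0 °C → rt
Reagents that add atoms: TsCl, Cc1ccc(cc1)S(Cl)(=O)=O
Why: O-tosylation activates the second arm without touching C–H or C–C bonds at the stereocentre.

**Step 10**
Reactants: 11
Product: 12, benzyl (S)-14-methylhexadecyl ether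
Conditions: Me2CuLi (4 equiv, from MeLi and CuI), Et2O, −30 → 0 °C
Reagents that add atoms: lithium dimethylcuprate, [Li+].C[Cu-]C (prepared from MeLi, [Li]C, and CuI)
Why: SN2 displacement of a primary tosylate by a Gilman cuprate turns CH2OTs into the ethyl branch, the reaction site is the CH2 and not the stereocentre, and the descriptor becomes S purely through CIP ranking.

**Step 11**
Reactants: 12
Product: 13, (S)-14-methylhexadecan-1-ol
Conditions: H2 (1 atm), 10% Pd/C, EtOH/EtOAc, rt
Reagents that add atoms: none
Why: Catalytic hydrogenolysis of the benzyl ether is clean because the molecule has no other reducible group.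

**Step 12**
Reactants: 14, 2,3-dihydroxybenzoic acid
Product: 15, benzyl 2,3-bis(benzyloxy)benzoate
Conditions: BnBr (3.6 equiv), K2CO3 (4 equiv), DMF, 60 °C
Reagents that add atoms: benzyl bromide, BrCc1ccccc1
Why: Exhaustive Williamson O-alkylation of both phenols and the carboxylate is the standard catechol-masking procedure from siderophore chemistry.

**Step 13**
Reactants: 15
Product: 16, 2,3-bis(benzyloxy)benzoic acid
Conditions: NaOH (aq, 5 equiv), MeOH/THF, reflux; then 1 M HCl
Reagents that add atoms: sodium hydroxide, [Na+].[OH-]
Why: Saponification (BAc2) cleaves only the benzyl ester, and the aryl benzyl ethers are base-stable.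

**Step 14**
Reactants: 13 and 16 (1.2 equiv)
Product: 17, (S)-14-methylhexadecyl 2,3-bis(benzyloxy)benzoate
Conditions: EDC·HCl (1.5 equiv), DMAP (0.3 equiv), CH2Cl2, rt
Reagents that add atoms: none
Why: Steglich esterification of an unhindered primary alcohol proceeds cleanly, and with the phenols masked there is no competing O-acylation or oligomerisation.

**Step 15**
Reactants: 17
Product: 18, gentiside C, (S)-14-methylhexadecyl 2,3-dihydroxybenzoate
Conditions: H2 (1 atm), 10% Pd/C, EtOAc/EtOH, rt. Filter and concentrate under neutral conditions.
Reagents that add atoms: none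
Why: Hydrogenolysis removes both aryl benzyl ethers, the alkyl ester and the saturated chain are inert, and neutral work-up avoids catechol oxidation.

## Compound list
| No. | Name | SMILES | Role |
|---|---|---|---|
| 1 | 2-methylpropane-1,3-diol | CC(CO)CO | starting material |
| 2 | (S)-3-hydroxy-2-methylpropyl acetate | OC[C@H](C)COC(C)=O | intermediate |
| 3 | (R)-3-[(tert-butyldiphenylsilyl)oxy]-2-methylpropyl acetate | CC(C)(C)[Si](c1ccccc1)(c1ccccc1)OC[C@H](C)COC(C)=O | intermediate |
| 4 | (R)-3-[(tert-butyldiphenylsilyl)oxy]-2-methylpropan-1-ol | CC(C)(C)[Si](c1ccccc1)(c1ccccc1)OC[C@H](C)CO | intermediate |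
| 5 | (S)-3-[(tert-butyldiphenylsilyl)oxy]-2-methylpropyl tosylate | CC(C)(C)[Si](c1ccccc1)(c1ccccc1)OC[C@H](C)COS(=O)(=O)c1ccc(C)cc1 | intermediate |
| 6 | 12-bromododecan-1-ol | OCCCCCCCCCCCCBr | starting material |
| 7 | benzyl 12-bromododecyl ether | BrCCCCCCCCCCCCOCc1ccccc1 | intermediate |
| 8 | [12-(benzyloxy)dodecyl]magnesium bromide | Br[Mg]CCCCCCCCCCCCOCc1ccccc1 | intermediate |
| 9 | tert-butyl{[(2R)-15-(benzyloxy)-2-methylpentadecyl]oxy}diphenylsilane | CC(C)(C)[Si](c1ccccc1)(c1ccccc1)OC[C@H](C)CCCCCCCCCCCCCOCc1ccccc1 | intermediate |
| 10 | (R)-15-(benzyloxy)-2-methylpentadecan-1-ol | OC[C@H](C)CCCCCCCCCCCCCOCc1ccccc1 | intermediate |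
| 11 | (R)-15-(benzyloxy)-2-methylpentadecyl tosylate | Cc1ccc(cc1)S(=O)(=O)OC[C@H](C)CCCCCCCCCCCCCOCc1ccccc1 | intermediate |
| 12 | benzyl (S)-14-methylhexadecyl ether | CC[C@H](C)CCCCCCCCCCCCCOCc1ccccc1 | intermediate |
| 13 | (S)-14-methylhexadecan-1-ol | CC[C@H](C)CCCCCCCCCCCCCO | intermediate |
| 14 | 2,3-dihydroxybenzoic acid | OC(=O)c1cccc(O)c1O | starting material |
| 15 | benzyl 2,3-bis(benzyloxy)benzoate | O=C(OCc1ccccc1)c1cccc(OCc2ccccc2)c1OCc1ccccc1 | intermediate |
| 16 | 2,3-bis(benzyloxy)benzoic acid | OC(=O)c1cccc(OCc2ccccc2)c1OCc1ccccc1 | intermediate |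
| 17 | (S)-14-methylhexadecyl 2,3-bis(benzyloxy)benzoate | CC[C@H](C)CCCCCCCCCCCCCOC(=O)c1cccc(OCc2ccccc2)c1OCc1ccccc1 | intermediate |
| 18 | gentiside C | CC[C@H](C)CCCCCCCCCCCCCOC(=O)c1cccc(O)c1O | target |

## Summary
**Total steps:** 15

**Longest linear sequence:** 11 (Steps 1–4, 7–11, 14, 15)

**Steps most likely to fail, each with a fallback:**
1. **Step 1.** The first acylation has only moderate intrinsic selectivity, so ee is bought with yield, and 2 can racemise by acyl migration.
   - Fallback: Zr-catalysed asymmetric carboalumination (ZACA) of allyl alcohol with Me3Al and catalytic (NMI)2ZrCl2, using the catalyst enantiomer that gives the S product.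
   - Iodinolysis then gives (S)-3-iodo-2-methylpropan-1-ol at about 80% ee.
   - Lipase/vinyl acetate acetylates away the minor R enantiomer, raising the ee to ≥99%.
   - TBDPS protection gives the iodide analogue of 5, which enters Step 7 directly.
2. **Steps 6/7.** Wurtz dimerisation of the long-chain Grignard and sluggish coupling at the β-branched tosylate are the risks.
   - Fallback: sulfone-anion coupling using the same fragments.
   - Convert 5 to the phenyl sulfone (PhSO2Na, DMF), deprotonate with n-BuLi, alkylate with bromide 7, and desulfonylate reductively (Na/Hg, Na2HPO4, MeOH) to give 9.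
3. **Step 10.** Incomplete displacement or competing reduction and elimination with the cuprate are the risks.
   - Fallback: one-carbon olefination instead of substitution.
   - Oxidise 10 with Dess–Martin periodinane and treat the aldehyde at once with Ph3P=CH2 (Wittig). Hydrogenation (H2, Pd/C) then saturates the alkene and cleaves the benzyl ether together, giving 13 directly.
   - The aldehyde is not stored, and the ee is checked after the Wittig step.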